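The route rests on cutting ring C at C3–C4. C3 is the only methylene of ring C, flanked by the C4 carbonyl and the O1-bearing stereocentre C2, so a C3=C4 enol ether is the ketone in masked form and can be closed by olefin metathesis. One operation therefore forges C3–C4 and ring C from a vinyl group on C2 and a 1-silyloxyvinyl group on C4a, leaving C2 untouched. The precursor is the tert-butyldimethylsilyl enol ether of a fully benzylated 2-hydroxyacetophenone (ring A carrying the 2,3-dioxygenated benzyl group at C6) whose ortho oxygen bears an (S)-1-phenylallyl group, installed by iridium-catalysed branched-selective allylic etherification.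

Key step: step 9

Remarks on the chemistry: flavanone numbering (O1, C2, C3, C4, C4a, C5–C8, C8a; ring A the phloroglucinol ring, ring C the pyranone) is used, and the target is 2S. The (Sa,S,S) phosphoramidite is assumed to give the S ether, following the usual sense of this catalyst family with heteroatom nucleophiles and cinnamyl carbonates. This sense is to be confirmed on the first batch; the mirror-image ligand is equally accessible.

Step 1
Reactants: 1 2,4,6-trihydroxybenzaldehyde
Product: 2 2,6-dihydroxy-4-(methoxymethoxy)benzaldehyde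
Conditions: MOMCl (1.05 equiv), i-Pr2NEt (1.1 equiv), THF, −10 to 0 °C
Reagents that add atoms: chloromethyl methyl ether, COCCl
Why: Williamson-type O-alkylation: the 4-hydroxyl is the most acidic one and the only one not held in a hydrogen bond to the formyl group, so one equivalent of the hard electrophile should etherify it first, and any bis-ether is removed by chromatography.

Step 2
Reactants: 2 2,6-dihydroxy-4-(methoxymethoxy)benzaldehyde
Product: 3 2,6-bis(benzyloxy)-4-(methoxymethoxy)benzaldehyde
Conditions: BnBr (2.5 equiv), K2CO3 (3 equiv), DMF, 60 °C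
Reagents that add atoms: benzyl bromide, BrCc1ccccc1
Why: Williamson etherification under forcing conditions alkylates both chelated ortho hydroxyls, while the methoxymethyl acetal and the non-enolisable aldehyde are inert to carbonate base.

Step 3
Reactants: 4 3-bromocatechol
Product: 5 1,2-bis(benzyloxy)-3-bromobenzene
Conditions: BnBr (2.3 equiv), K2CO3 (3 equiv), degassed DMF, rt
Reagents that add atoms: benzyl bromide, BrCc1ccccc1
Why: Williamson etherification of both catechol hydroxyls gives an aryl bromide whose ether groups tolerate the organolithium chemistry of step 4.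

Step 4
Reactants: 5 1,2-bis(benzyloxy)-3-bromobenzene; 3 2,6-bis(benzyloxy)-4-(methoxymethoxy)benzaldehyde
Product: 7 [2,6-bis(benzyloxy)-4-(methoxymethoxy)phenyl][2,3-bis(benzyloxy)phenyl]methanol (racemic), via aryllithium 6 (not isolated)
Conditions: 5 (1.2 equiv), n-BuLi (1.15 equiv), THF, −78 °C; then 3, −78 to −20 °C; H2O quench
Reagents that add atoms: none
Why: Bromine–lithium exchange at −78 °C outruns deprotonation of the benzylic ether positions, and the aryllithium then undergoes 1,2-addition to the non-enolisable aldehyde; the carbinol centre forms as a racemate and is erased in step 5.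

Step 5
Reactants: 7 [2,6-bis(benzyloxy)-4-(methoxymethoxy)phenyl][2,3-bis(benzyloxy)phenyl]methanol
Product: 9 3,5-bis(benzyloxy)-4-[2,3-bis(benzyloxy)benzyl]phenol, via MOM-protected diarylmethane 8 (not isolated)
Conditions: Et3SiH (3 equiv), CF3CO2H (2 equiv), CH2Cl2, −30 to 0 °C; then MeOH, conc. HCl, 40 °C, dilute
Reagents that add atoms: none
Why: Ionic hydrogenation: mild acid ionises the doubly benzylic carbinol to a cation stabilised by the trioxygenated ring, the silane delivers hydride to it, and the subsequent acid methanolysis of the methoxymethyl acetal frees the phenol while methanol traps the formaldehyde unit as dimethoxymethane and the benzyl ethers stay intact.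

Step 6
Reactants: 9 3,5-bis(benzyloxy)-4-[2,3-bis(benzyloxy)benzyl]phenol
Product: 11 1-{2,4-bis(benzyloxy)-3-[2,3-bis(benzyloxy)benzyl]-6-hydroxyphenyl}ethan-1-one, via aryl acetate 10 (not isolated)
Conditions: Ac2O (1.05 equiv), BF3·OEt2 (3 equiv), CH2Cl2, 0 °C then 40 °C; H2O quench
Reagents that add atoms: acetic anhydride, CC(=O)OC(C)=O
Why: Fries rearrangement: the phenol is O-acetylated and BF3 then shifts the acyl group to one of the two equivalent ortho positions (the para position carries the benzyl group), the single equivalent of anhydride and the hydrogen-bonded, deactivated product guarding against a second acylation.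

Step 7
Reactants: 11 1-{2,4-bis(benzyloxy)-3-[2,3-bis(benzyloxy)benzyl]-6-hydroxyphenyl}ethan-1-one; 12 cinnamyl methyl carbonate
Product: 13 1-{2,4-bis(benzyloxy)-3-[2,3-bis(benzyloxy)benzyl]-6-{[(1S)-1-phenylprop-2-en-1-yl]oxy}phenyl}ethan-1-one
Conditions: [Ir(cod)Cl]2 (2 mol %), (Sa,S,S)-O,O′-(1,1′-binaphthalene-2,2′-diyl) N,N-bis(1-phenylethyl)phosphoramidite (4 mol %), pre-activated with n-PrNH2; 12 (1.3 equiv), K3PO4 (1 equiv), THF, 25–40 °C
Reagents that add atoms: none
Why: Iridium-catalysed asymmetric allylic substitution: the cyclometalated iridium phosphoramidite complex ionises the carbonate to an allyl complex, the phenoxide attacks its phenyl-bearing terminus (branched selectivity), and the ligand dictates the face of attack, which sets the future C2 as S.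

Step 8
Reactants: 13 1-{2,4-bis(benzyloxy)-3-[2,3-bis(benzyloxy)benzyl]-6-{[(1S)-1-phenylprop-2-en-1-yl]oxy}phenyl}ethan-1-one
Product: 14 tert-butyl{[1-(2,4-bis(benzyloxy)-3-[2,3-bis(benzyloxy)benzyl]-6-{[(1S)-1-phenylprop-2-en-1-yl]oxy}phenyl)ethenyl]oxy}dimethylsilane
Conditions: TBSOTf (1.5 equiv), Et3N (3 equiv), CH2Cl2, −20 to 0 °C
Reagents that add atoms: tert-butyldimethylsilyl trifluoromethanesulfonate, CC(C)(C)[Si](C)(C)OS(=O)(=O)C(F)(F)F
Why: Soft enolisation: the silyl triflate activates the carbonyl oxygen and the amine removes a proton from the only enolisable position, the methyl group, giving the terminal silyl enol ether without a strong base that could deprotonate the allylic benzylic C–H of the stereocentre.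

Step 9
Reactants: 14 tert-butyl{[1-(2,4-bis(benzyloxy)-3-[2,3-bis(benzyloxy)benzyl]-6-{[(1S)-1-phenylprop-2-en-1-yl]oxy}phenyl)ethenyl]oxy}dimethylsilane
Product: 15 tert-butyl({(2S)-5,7-bis(benzyloxy)-6-[2,3-bis(benzyloxy)benzyl]-2-phenyl-2H-chromen-4-yl}oxy)dimethylsilane
Conditions: second-generation Grubbs catalyst (H2IMes)(PCy3)Cl2Ru=CHPh (10 mol % in two portions), degassed toluene (0.005 M), 40 °C, argon sparge, exclusion of light; cold filtration through Et3N-deactivated silica, used at once
Reagents that add atoms: none
Why: Ring-closing olefin metathesis: the benzylidene catalyst initiates at the unhindered vinyl group on C2, the new alkylidene (ruthenium on C3) engages the enol ether C=C so that C3 bonds to C4 and the metal to the CH2 terminus, and opening of the ruthenacyclobutane gives the C3=C4 enol ether and a ruthenium methylidene that carries the chain while ethene is swept out. The closest known reactions are the ring-closing metathesis of acyclic silyl enol ethers with terminal alkenes to cyclic silyl enol ethers, benzo-fused examples included, and the closure of 2-vinylaryl allyl ethers to 2H-chromenes with the same catalyst. Ring C closes as a six-membered ring by this intramolecular [2+2] cycloaddition–cycloreversion, the new double bond lying inside the ring and C3–C4 being the only skeletal bond made. No stereocentre is created: C2 was fixed in step 7 and none of its four bonds takes part, so its S configuration is carried through as long as the chromene is kept at or below 40 °C and in the dark, which suppresses reversible electrocyclic opening to the ortho-quinone methide. The step needs site selectivity in initiation and regioselectivity in the cycloaddition, because loading onto the enol ether or the reverse orientation would give an unreactive oxygen-stabilised carbene; the steric gap between the open vinyl group and the hindered 1,1-disubstituted enol ether secures both. High dilution keeps cross-metathesis of two allyl termini behind ring closure.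

Step 10
Reactants: 15 tert-butyl({(2S)-5,7-bis(benzyloxy)-6-[2,3-bis(benzyloxy)benzyl]-2-phenyl-2H-chromen-4-yl}oxy)dimethylsilane
Product: 16 (2S)-5,7-bis(benzyloxy)-6-[2,3-bis(benzyloxy)benzyl]-2-phenyl-2,3-dihydro-4H-chromen-4-one
Conditions: 1 M HCl, THF, 0 °C, dark
Reagents that add atoms: none
Why: Acid hydrolysis of a silyl enol ether: protonation at C3 and loss of the silyl group to water unveil the C4 ketone without any enolate, so that base-induced ring opening to the chalcone cannot scramble C2.

Step 11
Reactants: 16 (2S)-5,7-bis(benzyloxy)-6-[2,3-bis(benzyloxy)benzyl]-2-phenyl-2,3-dihydro-4H-chromen-4-one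
Product: 17 (2S)-6-(2,3-dihydroxybenzyl)-5,7-dihydroxy-2-phenyl-2,3-dihydro-4H-chromen-4-one
Conditions: H2 (1 atm), 10% Pd/C, EtOAc–MeOH, rt
Reagents that add atoms: none
Why: Catalytic hydrogenolysis cleaves the four O-benzyl bonds under neutral conditions that leave the ketone, now hydrogen-bonded to the 5-hydroxyl, and the C2 configuration untouched, the reaction being stopped at full debenzylation to avoid cleavage of the benzylic C2–O1 bond.

Compound list
1 | 2,4,6-trihydroxybenzaldehyde | O=Cc1c(O)cc(O)cc1O | starting material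
2 | 2,6-dihydroxy-4-(methoxymethoxy)benzaldehyde | O=Cc1c(O)cc(OCOC)cc1O | intermediate
3 | 2,6-bis(benzyloxy)-4-(methoxymethoxy)benzaldehyde | O=Cc1c(OCc2ccccc2)cc(OCOC)cc1OCc1ccccc1 | intermediate
4 | 3-bromocatechol (3-bromobenzene-1,2-diol) | Oc1cccc(Br)c1O | starting material
5 | 1,2-bis(benzyloxy)-3-bromobenzene | Brc1cccc(OCc2ccccc2)c1OCc1ccccc1 | intermediate
6 | [2,3-bis(benzyloxy)phenyl]lithium | [Li]c1cccc(OCc2ccccc2)c1OCc1ccccc1 | intermediate
7 | [2,6-bis(benzyloxy)-4-(methoxymethoxy)phenyl][2,3-bis(benzyloxy)phenyl]methanol (racemic) | OC(c1cccc(OCc2ccccc2)c1OCc1ccccc1)c1c(OCc2ccccc2)cc(OCOC)cc1OCc1ccccc1 | intermediate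
8 | 1,3-bis(benzyloxy)-2-[2,3-bis(benzyloxy)benzyl]-5-(methoxymethoxy)benzene | COCOc1cc(OCc2ccccc2)c(Cc2cccc(OCc3ccccc3)c2OCc2ccccc2)c(OCc2ccccc2)c1 | intermediate
9 | 3,5-bis(benzyloxy)-4-[2,3-bis(benzyloxy)benzyl]phenol | Oc1cc(OCc2ccccc2)c(Cc2cccc(OCc3ccccc3)c2OCc2ccccc2)c(OCc2ccccc2)c1 | intermediate
10 | 3,5-bis(benzyloxy)-4-[2,3-bis(benzyloxy)benzyl]phenyl acetate | CC(=O)Oc1cc(OCc2ccccc2)c(Cc2cccc(OCc3ccccc3)c2OCc2ccccc2)c(OCc2ccccc2)c1 | intermediate
11 | 1-{2,4-bis(benzyloxy)-3-[2,3-bis(benzyloxy)benzyl]-6-hydroxyphenyl}ethan-1-one | CC(=O)c1c(O)cc(OCc2ccccc2)c(Cc2cccc(OCc3ccccc3)c2OCc2ccccc2)c1OCc1ccccc1 | intermediate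
12 | cinnamyl methyl carbonate, (E)-methyl 3-phenylprop-2-en-1-yl carbonate | COC(=O)OC/C=C/c1ccccc1 | starting material
13 | 1-{2,4-bis(benzyloxy)-3-[2,3-bis(benzyloxy)benzyl]-6-{[(1S)-1-phenylprop-2-en-1-yl]oxy}phenyl}ethan-1-one | C=C[C@@H](c1ccccc1)Oc1cc(OCc2ccccc2)c(Cc2cccc(OCc3ccccc3)c2OCc2ccccc2)c(OCc2ccccc2)c1C(C)=O | intermediate
14 | tert-butyl{[1-(2,4-bis(benzyloxy)-3-[2,3-bis(benzyloxy)benzyl]-6-{[(1S)-1-phenylprop-2-en-1-yl]oxy}phenyl)ethenyl]oxy}dimethylsilane | C=C[C@@H](c1ccccc1)Oc1cc(OCc2ccccc2)c(Cc2cccc(OCc3ccccc3)c2OCc2ccccc2)c(OCc2ccccc2)c1C(=C)O[Si](C)(C)C(C)(C)C | intermediate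
15 | tert-butyl({(2S)-5,7-bis(benzyloxy)-6-[2,3-bis(benzyloxy)benzyl]-2-phenyl-2H-chromen-4-yl}oxy)dimethylsilane | CC(C)(C)[Si](C)(C)OC1=C[C@@H](c2ccccc2)Oc2cc(OCc3ccccc3)c(Cc3cccc(OCc4ccccc4)c3OCc3ccccc3)c(OCc3ccccc3)c21 | intermediate
16 | (2S)-5,7-bis(benzyloxy)-6-[2,3-bis(benzyloxy)benzyl]-2-phenyl-2,3-dihydro-4H-chromen-4-one | O=C1C[C@@H](c2ccccc2)Oc2cc(OCc3ccccc3)c(Cc3cccc(OCc4ccccc4)c3OCc3ccccc3)c(OCc3ccccc3)c21 | intermediate
17 | (2S)-6-(2,3-dihydroxybenzyl)-5,7-dihydroxy-2-phenyl-2,3-dihydro-4H-chromen-4-one | O=C1C[C@@H](c2ccccc2)Oc2cc(O)c(Cc3cccc(O)c3O)c(O)c21 | target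

Total step count: 11. Longest linear sequence: 10 steps (steps 1, 2 and 4–11, from 2,4,6-trihydroxybenzaldehyde); step 3 is the side branch.

Steps most likely to fail

Step 9. Several processes may defeat the ring closure:
- it may stall because the 1,1-disubstituted enol ether is flanked by two ortho oxygen substituents;
- the allyl termini may dimerise by cross-metathesis;
- the allyl ether may isomerise through ruthenium hydride species;
- the chromene may lose optical purity by reversible electrocyclic ring opening.

The fallback leaves the metathesis route at acetophenone 11 and makes the C2–phenyl bond last. Condensation of 11 with N,N-dimethylformamide dimethyl acetal (toluene, 90 °C) should give the enaminone (E)-1-{2,4-bis(benzyloxy)-3-[2,3-bis(benzyloxy)benzyl]-6-hydroxyphenyl}-3-(dimethylamino)prop-2-en-1-one F1. Acid (HCl, CH2Cl2, rt) should cyclise it with loss of dimethylamine to 5,7-bis(benzyloxy)-6-[2,3-bis(benzyloxy)benzyl]-4H-chromen-4-one F2. Enantioselective conjugate addition of phenylboronic acid to this chromone (Pd(OCOCF3)2, the enantiomer of 4-tert-butyl-2-(pyridin-2-yl)-4,5-dihydrooxazole that gives the 2S adduct, NH4PF6, H2O, ClCH2CH2Cl, 60 °C) returns the route at protected flavanone 16.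

Step 7. The chelated, electron-poor ortho-acyl phenoxide may attack the allyl–iridium intermediate only slowly, and the ether once formed may re-ionise; both would erode branched selectivity and enantiomeric purity. The fallback sets out from 11 and takes the stereocentre from a chiral alcohol instead of the catalyst. Mitsunobu etherification with commercial (R)-1-phenylprop-2-en-1-ol (PPh3, DIAD, toluene, 0 °C) should displace with inversion and return the route at allyl ether 13. It makes no compound outside the list (none F0).

Step 6. A second acylation at the remaining ortho position, Lewis-acid loss of the benzyl ether next to the new carbonyl, or acidolytic cleavage of the electron-rich diarylmethane may occur. The fallback sets out from phenol 9 and avoids strong Lewis acids: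
- magnesium-mediated ortho-formylation (MgCl2, Et3N, paraformaldehyde, MeCN, reflux) should give 2,4-bis(benzyloxy)-3-[2,3-bis(benzyloxy)benzyl]-6-hydroxybenzaldehyde F3;
- MeMgBr (3 equiv, THF, 0 °C) should add to give racemic 3,5-bis(benzyloxy)-4-[2,3-bis(benzyloxy)benzyl]-2-(1-hydroxyethyl)phenol F4;
- oxidation of the benzylic alcohol with MnO2 (CH2Cl2, rt) returns the route at acetophenone 11.

Further compounds
F1 | step 9 | (E)-1-{2,4-bis(benzyloxy)-3-[2,3-bis(benzyloxy)benzyl]-6-hydroxyphenyl}-3-(dimethylamino)prop-2-en-1-one | CN(C)/C=C/C(=O)c1c(O)cc(OCc2ccccc2)c(Cc2cccc(OCc3ccccc3)c2OCc2ccccc2)c1OCc1ccccc1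
F2 | step 9 | 5,7-bis(benzyloxy)-6-[2,3-bis(benzyloxy)benzyl]-4H-chromen-4-one | O=c1ccoc2cc(OCc3ccccc3)c(Cc3cccc(OCc4ccccc4)c3OCc3ccccc3)c(OCc3ccccc3)c12
F0 | step 7 | none | none
F3 | step 6 | 2,4-bis(benzyloxy)-3-[2,3-bis(benzyloxy)benzyl]-6-hydroxybenzaldehyde | O=Cc1c(O)cc(OCc2ccccc2)c(Cc2cccc(OCc3ccccc3)c2OCc2ccccc2)c1OCc1ccccc1
F4 | step 6 | 3,5-bis(benzyloxy)-4-[2,3-bis(benzyloxy)benzyl]-2-(1-hydroxyethyl)phenol (racemic) | CC(O)c1c(O)cc(OCc2ccccc2)c(Cc2cccc(OCc3ccccc3)c2OCc2ccccc2)c1OCc1ccccc1
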